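**Retrosynthetic overview**

1. Target 34 is 6β-acetoxylabda-8,13-dien-15,16-olide. The acetate and the 6β-hydroxyl come from a C6 ketone (hydride from the α face), the C8=C9 olefin of ring B from ring-closing metathesis of C9=CH2 with a methallyl ketone on C6, and the butenolide from a 3-furyl group.
2. The strategy rests on the vicinal pair C5 (tertiary CH between C4 and C6) and C10 (quaternary, bearing C20) of ring A. Both centres are set, and ring A is closed, when the silyl ketene acetal of a δ-lactone spanning C2 to C6 undergoes a [3,3] shift that forms C5–C10 and breaks C2–O.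
3. The (R)-6-[(Z)-dienyl] lactone comes from a 1,5-diol by oxidative lactonisation. Its Z-diene comes from Suzuki coupling of a (Z)-alkenyl iodide with a 2-boryl-1-alkene; the iodide is made from 3,3-dimethylglutaric anhydride (ynone, transfer hydrogenation at C2, anti-hydroalumination/iodination), the boronate from furan-3-ylmethanol and 2,3-dibromopropene.
4. Ring A is formed first (step 10), ring B second (step 18). In between, the ring A olefin C1=C2 is hydrogenated while C9=CH2 is masked as an iodolactone, and the furan is oxidised to the butenolide before ring B is closed.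

Key step: step 10

Remark: labdane numbering is used for all carbon atoms, also in the fragments (C6 = acetoxy carbon, C8=C9 = ring B olefin, C10 = quaternary ring-fusion carbon). Centres that are destroyed later (the lactol carbons of 17 and 24, C9 of 22–24, C6 of 27–30) are carried as epimer mixtures.

**Route**

Step 1
Reactants: 1 3,3-dimethylglutaric anhydride
Product: 2 5-[methoxy(methyl)amino]-3,3-dimethyl-5-oxopentanoic acid
Conditions: MeNH(OMe)·HCl, Et3N, CH2Cl2, 0 °C → rt; then 1 M HCl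
Reagents that add atoms: N,O-dimethylhydroxylamine hydrochloride, CNOC.Cl
Why: Nucleophilic ring opening of the symmetrical cyclic anhydride by the liberated amine gives the Weinreb amide acid directly, and the carboxylate that forms is not attacked further.

Step 2
Reactants: 2 5-[methoxy(methyl)amino]-3,3-dimethyl-5-oxopentanoic acid; 3 prop-1-yn-1-ylmagnesium bromide (2.5 equiv)
Product: 4 3,3-dimethyl-5-oxooct-6-ynoic acid
Conditions: THF, −20 → 0 °C; then 1 M HCl
Reagents that add atoms: none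
Why: Weinreb ketone synthesis, in which the first equivalent of the alkynyl Grignard reagent only deprotonates the acid and the second adds to the amide to give a chelated adduct that releases the ynone on acidic work-up, so over-addition is not expected.

Step 3
Reactants: 4 3,3-dimethyl-5-oxooct-6-ynoic acid
Product: 6 (6R)-4,4-dimethyl-6-(prop-1-yn-1-yl)oxan-2-one, via hydroxy acid 5 (not isolated)
Conditions: RuCl(p-cymene)[(R,R)-TsDPEN] (1 mol %), HCO2H/Et3N (5:2), CH2Cl2, rt; then TsOH (cat.), PhMe, 40 °C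
Reagents that add atoms: none
Why: Noyori asymmetric transfer hydrogenation of an α,β-acetylenic ketone, in which the alkynyl group takes the place of the aryl group of the usual model so that the (R,R)-catalyst should give the (R)-carbinol at C2, followed by acid-catalysed closure of the δ-hydroxy acid to the lactone (gem-dimethyl effect).

Step 4
Reactants: 6 (6R)-4,4-dimethyl-6-(prop-1-yn-1-yl)oxan-2-one
Product: 8 (5R,6Z)-7-iodo-3,3-dimethyloct-6-ene-1,5-diol, via cyclic alkenylalanate 7 (not isolated)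
Conditions: NaAlH2(OCH2CH2OMe)2 (4 equiv), THF, 0 °C → rt; then I2, THF, −78 → 0 °C
Reagents that add atoms: iodine, II
Why: The hydride first reduces the lactone to the diol dialkoxide, the propargylic alkoxide then directs anti-hydroalumination of the alkyne (aluminium on the distal carbon C10 in a five-membered alanate), and iodinolysis with retention gives the (Z)-3-iodoallylic alcohol with C2 untouched.

Step 5
Reactants: 9 furan-3-ylmethanol
Product: 10 3-(chloromethyl)furan
Conditions: SOCl2, pyridine, Et2O, 0 °C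
Reagents that add atoms: thionyl chloride, O=S(Cl)Cl
Why: Chlorodehydroxylation through the chlorosulfite, with pyridine taking up HCl so that the acid-sensitive furan survives.

Step 6
Reactants: 10 3-(chloromethyl)furan; 11 2,3-dibromoprop-1-ene
Product: 13 3-(3-bromobut-3-en-1-yl)furan, via Grignard reagent 12 (not isolated)
Conditions: Mg, THF, 0 °C; then 11, CuI (5 mol %), −20 °C → rt
Reagents that add atoms: none
Why: Copper-catalysed allylic substitution by the benzylic-type Grignard reagent on the allylic bromide of 11 (SN2 and SN2' attack give the same product), which leaves the vinylic bromide untouched.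

Step 7
Reactants: 13 3-(3-bromobut-3-en-1-yl)furan
Product: 15 2-[4-(furan-3-yl)but-1-en-2-yl]-4,4,5,5-tetramethyl-1,3,2-dioxaborolane, via alkenyllithium 14 (not isolated)
Conditions: t-BuLi (2.0 equiv), Et2O, −78 °C; then i-PrOBpin, −78 °C → rt; H2O
Reagents that add atoms: 2-isopropoxy-4,4,5,5-tetramethyl-1,3,2-dioxaborolane, CC(C)OB1OC(C)(C)C(C)(C)O1
Why: Bromine–lithium exchange at −78 °C is much faster than deprotonation of the furan, and the alkenyllithium is trapped by the borate ester to give the pinacol alkenylboronate.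

Step 8
Reactants: 8 (5R,6Z)-7-iodo-3,3-dimethyloct-6-ene-1,5-diol; 15 2-[4-(furan-3-yl)but-1-en-2-yl]-4,4,5,5-tetramethyl-1,3,2-dioxaborolane
Product: 16 (5R,6Z)-10-(furan-3-yl)-3,3,7-trimethyl-8-methylidenedec-6-ene-1,5-diol
Conditions: PdCl2(dppf) (5 mol %), K3PO4, THF/H2O, 45 °C
Reagents that add atoms: none
Why: Suzuki–Miyaura coupling of an alkenyl iodide with an alkenylboronate goes with retention at both sp2 carbons, so the Z geometry set in step 4 (C9 cis to C2) is carried into the diene, and the free hydroxyl groups are tolerated.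

Step 9
Reactants: 16 (5R,6Z)-10-(furan-3-yl)-3,3,7-trimethyl-8-methylidenedec-6-ene-1,5-diol
Product: 18 (6R)-6-[(1Z)-5-(furan-3-yl)-2-methyl-3-methylidenepent-1-en-1-yl]-4,4-dimethyloxan-2-one, via lactol 17 (not isolated)
Conditions: TEMPO (20 mol %), PhI(OAc)2 (2.5 equiv), CH2Cl2, rt
Reagents that add atoms: none
Why: Oxoammonium-mediated oxidative lactonisation, selective for the primary alcohol; the aldehyde is trapped by the C2 hydroxyl as the six-membered lactol, which should be oxidised on to the lactone faster than the hindered secondary dienyl alcohol is attacked.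

Step 10
Reactants: 18 (6R)-6-[(1Z)-5-(furan-3-yl)-2-methyl-3-methylidenepent-1-en-1-yl]-4,4-dimethyloxan-2-one
Product: 21 (1S,2S)-2-[4-(furan-3-yl)but-1-en-2-yl]-2,6,6-trimethylcyclohex-3-ene-1-carboxylic acid, via silyl ketene acetal 19 (not isolated), via trimethylsilyl ester 20 (not isolated)
Conditions: LiN(i-Pr)2, Me3SiCl/Et3N, THF, −78 °C → rt; PhMe, 105 °C; then 1 M HCl, THF, rt
Reagents that add atoms: none
Why: Deprotonation at C5 and O-silylation give the cyclic silyl ketene acetal 19, whose [3,3]-sigmatropic shift forms C5–C10 and breaks C2–O (Ireland–Claisen rearrangement; the closest known type is the ring contraction of 6-alkenyl δ-lactone silyl ketene acetals to cyclohexenecarboxylic acids). Ring A (C5–C4–C3–C2=C1–C10) closes by this pericyclic contraction of the lactone and not by an ionic cyclisation: the lactone carbons C2 to C5 stay linked and C1 and C10 are drawn into the ring. Because the ketene acetal double bond lies inside the lactone ring, only a boat-like transition state shaped like bicyclo[2.2.2]octane is possible, so C5 bonds to the olefin face from which the C2–O bond departs. C10 is therefore set by 1,3-transfer of the (R)-C2 centre together with the Z geometry, and C5 by the enforced boat, which places the carboxyl cis to the C10 methyl and trans to C9 (5S,10S, the trans-decalin relationship). The step needs this single pathway to outrun fragmentation of the ketene acetal; the tether excludes a chair, the Z-olefin is configurationally stable and C5 is the only enolisable position. Acidic work-up hydrolyses the silyl ester 20 to the acid.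

Step 11
Reactants: 21 (1S,2S)-2-[4-(furan-3-yl)but-1-en-2-yl]-2,6,6-trimethylcyclohex-3-ene-1-carboxylic acid
Product: 22 (3aS,7aS)-3-[2-(furan-3-yl)ethyl]-3-(iodomethyl)-3a,7,7-trimethyl-3a,6,7,7a-tetrahydro-2-benzofuran-1(3H)-one (C3 epimers)
Conditions: I2, NaHCO3, MeCN, 0 °C, dark
Reagents that add atoms: iodine, II
Why: Iodolactonisation, in which the more nucleophilic 1,1-disubstituted C9=CH2 olefin is attacked in the Markovnikov sense by the carboxylate on C5 (5-exo closure to a trans-fused γ-lactone, C6 and C9 being trans-diequatorial), so that this olefin is masked while the ring A olefin is reduced and ring A can no longer enter a ring-rearrangement metathesis in step 18.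

Step 12
Reactants: 22 iodolactone (C3 epimers)
Product: 23 (3aS,7aS)-3-[2-(furan-3-yl)ethyl]-3-(iodomethyl)-3a,7,7-trimethyl-3a,4,5,6,7,7a-hexahydro-2-benzofuran-1(3H)-one (C3 epimers)
Conditions: H2 (3 atm), RhCl(PPh3)3 (10 mol %), PhH/EtOH (1:1), rt
Reagents that add atoms: none
Why: Homogeneous hydrogenation with RhCl(PPh3)3 reduces the cis-disubstituted C1=C2 olefin, now the only non-aromatic C=C bond, and leaves the furan and the neopentyl-type iodide alone; no stereocentre is formed.

Step 13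
Reactants: 23 saturated iodolactone
Product: 24 (3aS,7aS)-3-[2-(furan-3-yl)ethyl]-3-(iodomethyl)-3a,7,7-trimethyl-1,3,3a,4,5,6,7,7a-octahydro-2-benzofuran-1-ol (epimers at C1 and C3)
Conditions: i-Bu2AlH (1.2 equiv), CH2Cl2, −78 °C
Reagents that add atoms: none
Why: Partial reduction of the lactone at −78 °C stops at the aluminium hemiacetal, which gives the lactol on work-up.

Step 14
Reactants: 24 iodo lactol
Product: 25 (1S,2S)-2-[4-(furan-3-yl)but-1-en-2-yl]-2,6,6-trimethylcyclohexane-1-carbaldehyde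
Conditions: Zn dust, THF/H2O (4:1), ultrasound, 40 °C
Reagents that add atoms: none
Why: Bernet–Vasella-type reductive fragmentation, in which zinc inserts into the C–I bond and β-elimination of the ring oxygen regenerates C9=CH2 while the hemiacetal collapses to the C6 aldehyde; C5 keeps its configuration, which is also the more stable one (formyl equatorial, trans to C9).

Step 15
Reactants: 25 aldehyde; 26 2-methylallylmagnesium chloride
Product: 27 1-{(1S,2S)-2-[4-(furan-3-yl)but-1-en-2-yl]-2,6,6-trimethylcyclohexyl}-3-methylbut-3-en-1-ol (C6 epimers)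
Conditions: THF, −78 → 0 °C; H2O
Reagents that add atoms: none
Why: Grignard addition of the allylic reagent to the hindered aldehyde through a six-membered transition state; the C6 configuration need not be controlled because C6 is oxidised in step 17.

Step 16
Reactants: 27 furyl alcohol (C6 epimers)
Product: 30 4-{3-[(1S,2S)-2-(1-hydroxy-3-methylbut-3-en-1-yl)-1,3,3-trimethylcyclohexyl]but-3-en-1-yl}furan-2(5H)-one (C6 epimers), via endoperoxide 28 (not isolated), via hydroxybutenolide 29 (not isolated)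
Conditions: O2, hν (visible), tetraphenylporphyrin (cat.), i-Pr2NEt, CH2Cl2, −78 °C; then NaBH4, EtOH, 0 °C; 1 M HCl
Reagents that add atoms: oxygen, O=O
Why: [4+2] addition of singlet oxygen to the furan (much faster than the ene reaction of 1,1-disubstituted olefins), base-induced fragmentation of the endoperoxide by removal of the less hindered hydrogen on C15 to give the 16-hydroxy-15,16-olide regioselectively, and borohydride reduction of its open aldehyde form with relactonisation to the butenolide.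

Step 17
Reactants: 30 butenolide alcohol (C6 epimers)
Product: 31 4-{3-[(1S,2S)-1,3,3-trimethyl-2-(3-methylbut-3-enoyl)cyclohexyl]but-3-en-1-yl}furan-2(5H)-one
Conditions: Dess–Martin periodinane, pyridine, CH2Cl2, 0 °C → rt
Reagents that add atoms: none
Why: Dess–Martin oxidation under buffered, non-enolising conditions should give the β,γ-unsaturated ketone without migration of the 1,1-disubstituted olefin into conjugation, and it merges the two C6 epimers.

Step 18
Reactants: 31 diene ketone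
Product: 32 4-{2-[(4aS,8aS)-2,5,5,8a-tetramethyl-4-oxo-3,4,4a,5,6,7,8,8a-octahydronaphthalen-1-yl]ethyl}furan-2(5H)-one (6-oxolabda-8,13-dien-15,16-olide)
Conditions: second-generation Hoveyda–Grubbs catalyst RuCl2(H2IMes)(=CH-C6H4-2-O-i-Pr) (10 mol %), 1,4-benzoquinone (10 mol %), PhMe, 80 °C, argon sparge
Reagents that add atoms: none
Why: Ring-closing metathesis of the two 1,1-disubstituted olefins, held gauche across C5–C10 (C6 and C9 both equatorial on ring A), closes ring B as the tetrasubstituted C8=C9 cyclohexene with loss of ethene; ring A is saturated so no ring-rearrangement pathway exists, the butenolide olefin is inert, and benzoquinone suppresses hydride-mediated olefin migration.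

Step 19
Reactants: 32 6-oxolabda-8,13-dien-15,16-olide
Product: 33 4-{2-[(4R,4aS,8aS)-4-hydroxy-2,5,5,8a-tetramethyl-3,4,4a,5,6,7,8,8a-octahydronaphthalen-1-yl]ethyl}furan-2(5H)-one (6β-hydroxylabda-8,13-dien-15,16-olide)
Conditions: NaBH4, MeOH, 0 °C
Reagents that add atoms: none
Why: Borohydride reduction in which hydride attacks C6 from the α face, because the β face is shielded by the syn-axial methyl groups on C10 and C4, giving the axial 6β-alcohol (6R); the β-substituted butenolide should survive at 0 °C.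

Step 20
Reactants: 33 6β-hydroxylabda-8,13-dien-15,16-olide
Product: 34 (1R,4aS,8aS)-3,4a,8,8-tetramethyl-4-[2-(5-oxo-2,5-dihydrofuran-3-yl)ethyl]-1,2,4a,5,6,7,8,8a-octahydronaphthalen-1-yl acetate (6β-acetoxylabda-8,13-dien-15,16-olide)
Conditions: Ac2O, DMAP, pyridine, 50 °C
Reagents that add atoms: acetic anhydride, CC(=O)OC(C)=O
Why: DMAP-catalysed acylation; the axial, hindered 6β-hydroxyl needs the nucleophilic catalyst and gentle warming, and no stereocentre is touched.

**Compound list**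

1 | 3,3-dimethylglutaric anhydride | CC1(C)CC(=O)OC(=O)C1 | starting material
2 | 5-[methoxy(methyl)amino]-3,3-dimethyl-5-oxopentanoic acid | CON(C)C(=O)CC(C)(C)CC(=O)O | intermediate
3 | prop-1-yn-1-ylmagnesium bromide | CC#C[Mg]Br | starting material
4 | 3,3-dimethyl-5-oxooct-6-ynoic acid | CC#CC(=O)CC(C)(C)CC(=O)O | intermediate
5 | (5R)-5-hydroxy-3,3-dimethyloct-6-ynoic acid | CC#C[C@H](O)CC(C)(C)CC(=O)O | intermediate (not isolated)
6 | (6R)-4,4-dimethyl-6-(prop-1-yn-1-yl)oxan-2-one | CC#C[C@H]1CC(C)(C)CC(=O)O1 | intermediate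
7 | cyclic sodium alkenylalanate of (5R)-3,3-dimethyloct-6-yne-1,5-diol (aluminium on C7 and on the C5 oxygen; drawn with the primary hydroxyl free) | [Na+].CC1=C[C@@H](CC(C)(C)CCO)O[Al-]1(OCCOC)OCCOC | intermediate (not isolated)
8 | (5R,6Z)-7-iodo-3,3-dimethyloct-6-ene-1,5-diol | C/C(I)=C/[C@H](O)CC(C)(C)CCO | intermediate
9 | furan-3-ylmethanol | OCc1ccoc1 | starting material
10 | 3-(chloromethyl)furan | ClCc1ccoc1 | intermediate
11 | 2,3-dibromoprop-1-ene | C=C(Br)CBr | starting material
12 | (furan-3-ylmethyl)magnesium chloride | Cl[Mg]Cc1ccoc1 | intermediate (not isolated)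
13 | 3-(3-bromobut-3-en-1-yl)furan | C=C(Br)CCc1ccoc1 | intermediate
14 | [4-(furan-3-yl)but-1-en-2-yl]lithium | [Li]C(=C)CCc1ccoc1 | intermediate (not isolated)
15 | 2-[4-(furan-3-yl)but-1-en-2-yl]-4,4,5,5-tetramethyl-1,3,2-dioxaborolane | C=C(CCc1ccoc1)B1OC(C)(C)C(C)(C)O1 | intermediate
16 | (5R,6Z)-10-(furan-3-yl)-3,3,7-trimethyl-8-methylidenedec-6-ene-1,5-diol | OCCC(C)(C)C[C@@H](O)/C=C(/C)\C(=C)CCc1ccoc1 | intermediate
17 | (6R)-6-[(1Z)-5-(furan-3-yl)-2-methyl-3-methylidenepent-1-en-1-yl]-4,4-dimethyloxan-2-ol (anomers) | OC1CC(C)(C)C[C@@H](O1)/C=C(/C)\C(=C)CCc1ccoc1 | intermediate (not isolated)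
18 | (6R)-6-[(1Z)-5-(furan-3-yl)-2-methyl-3-methylidenepent-1-en-1-yl]-4,4-dimethyloxan-2-one | O=C1CC(C)(C)C[C@@H](O1)/C=C(/C)\C(=C)CCc1ccoc1 | intermediate (key-step precursor)
19 | {[(2R)-2-[(1Z)-5-(furan-3-yl)-2-methyl-3-methylidenepent-1-en-1-yl]-4,4-dimethyl-3,4-dihydro-2H-pyran-6-yl]oxy}trimethylsilane | C[Si](C)(C)OC1=CC(C)(C)C[C@@H](O1)/C=C(/C)\C(=C)CCc1ccoc1 | intermediate (not isolated)
20 | trimethylsilyl (1S,2S)-2-[4-(furan-3-yl)but-1-en-2-yl]-2,6,6-trimethylcyclohex-3-ene-1-carboxylate | C[Si](C)(C)OC(=O)[C@H]1C(C)(C)CC=C[C@]1(C)C(=C)CCc1ccoc1 | intermediate (not isolated)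
21 | (1S,2S)-2-[4-(furan-3-yl)but-1-en-2-yl]-2,6,6-trimethylcyclohex-3-ene-1-carboxylic acid | OC(=O)[C@H]1C(C)(C)CC=C[C@]1(C)C(=C)CCc1ccoc1 | intermediate (key-step product)
22 | (3aS,7aS)-3-[2-(furan-3-yl)ethyl]-3-(iodomethyl)-3a,7,7-trimethyl-3a,6,7,7a-tetrahydro-2-benzofuran-1(3H)-one (C3 epimers) | O=C1OC(CI)(CCc2ccoc2)[C@@]3(C)C=CCC(C)(C)[C@H]13 | intermediate
23 | (3aS,7aS)-3-[2-(furan-3-yl)ethyl]-3-(iodomethyl)-3a,7,7-trimethyl-3a,4,5,6,7,7a-hexahydro-2-benzofuran-1(3H)-one (C3 epimers) | O=C1OC(CI)(CCc2ccoc2)[C@@]3(C)CCCC(C)(C)[C@H]13 | intermediate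
24 | (3aS,7aS)-3-[2-(furan-3-yl)ethyl]-3-(iodomethyl)-3a,7,7-trimethyl-1,3,3a,4,5,6,7,7a-octahydro-2-benzofuran-1-ol (epimers at C1 and C3) | OC1OC(CI)(CCc2ccoc2)[C@@]3(C)CCCC(C)(C)[C@H]13 | intermediate
25 | (1S,2S)-2-[4-(furan-3-yl)but-1-en-2-yl]-2,6,6-trimethylcyclohexane-1-carbaldehyde | O=C[C@H]1C(C)(C)CCC[C@]1(C)C(=C)CCc1ccoc1 | intermediate
26 | 2-methylallylmagnesium chloride | C=C(C)C[Mg]Cl | starting material
27 | 1-{(1S,2S)-2-[4-(furan-3-yl)but-1-en-2-yl]-2,6,6-trimethylcyclohexyl}-3-methylbut-3-en-1-ol (C6 epimers) | C=C(C)CC(O)[C@H]1C(C)(C)CCC[C@]1(C)C(=C)CCc1ccoc1 | intermediate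
28 | furan endoperoxide of 27 (5-substituted 2,3,7-trioxabicyclo[2.2.1]hept-5-ene) | C=C(C)CC(O)[C@H]1C(C)(C)CCC[C@]1(C)C(=C)CCC1=CC2OOC1O2 | intermediate (not isolated)
29 | 5-hydroxy-4-{3-[(1S,2S)-2-(1-hydroxy-3-methylbut-3-en-1-yl)-1,3,3-trimethylcyclohexyl]but-3-en-1-yl}furan-2(5H)-one | C=C(C)CC(O)[C@H]1C(C)(C)CCC[C@]1(C)C(=C)CCC1=CC(=O)OC1O | intermediate (not isolated)
30 | 4-{3-[(1S,2S)-2-(1-hydroxy-3-methylbut-3-en-1-yl)-1,3,3-trimethylcyclohexyl]but-3-en-1-yl}furan-2(5H)-one (C6 epimers) | C=C(C)CC(O)[C@H]1C(C)(C)CCC[C@]1(C)C(=C)CCC1=CC(=O)OC1 | intermediate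
31 | 4-{3-[(1S,2S)-1,3,3-trimethyl-2-(3-methylbut-3-enoyl)cyclohexyl]but-3-en-1-yl}furan-2(5H)-one | C=C(C)CC(=O)[C@H]1C(C)(C)CCC[C@]1(C)C(=C)CCC1=CC(=O)OC1 | intermediate
32 | 4-{2-[(4aS,8aS)-2,5,5,8a-tetramethyl-4-oxo-3,4,4a,5,6,7,8,8a-octahydronaphthalen-1-yl]ethyl}furan-2(5H)-one | O=C1CC(C)=C(CCC2=CC(=O)OC2)[C@@]2(C)CCCC(C)(C)[C@H]12 | intermediate
33 | 4-{2-[(4R,4aS,8aS)-4-hydroxy-2,5,5,8a-tetramethyl-3,4,4a,5,6,7,8,8a-octahydronaphthalen-1-yl]ethyl}furan-2(5H)-one | O[C@@H]1CC(C)=C(CCC2=CC(=O)OC2)[C@@]2(C)CCCC(C)(C)[C@H]12 | intermediate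
34 | (1R,4aS,8aS)-3,4a,8,8-tetramethyl-4-[2-(5-oxo-2,5-dihydrofuran-3-yl)ethyl]-1,2,4a,5,6,7,8,8a-octahydronaphthalen-1-yl acetate | CC(=O)O[C@@H]1CC(C)=C(CCC2=CC(=O)OC2)[C@@]2(C)CCCC(C)(C)[C@H]12 | target

**Step count**

Total: 20 steps. Longest linear sequence: 17 steps (steps 1–4 and 8–20, from anhydride 1).

**Steps most likely to fail**

Step 10. The boat presses the C9 substituent against the C3–C4 bridge and one C4 methyl group, so the rearrangement may be slower than fragmentation or C-silylation of the ketene acetal, and the lactone would then be consumed without C5–C10 bond formation. The fallback replaces the boat by an open-chain chair and closes ring A afterwards; it sets out from boronate 15 and comes back at acid 21. Purchased pent-3-yn-2-one is reduced as in step 3, but with the (S,S)-catalyst, to (2S)-pent-3-yn-2-ol F1. Treatment as in step 4 gives (2S,3Z)-4-iodopent-3-en-2-ol F2. Suzuki coupling of F2 with 15 under the conditions of step 8 gives (2S,3Z)-7-(furan-3-yl)-4-methyl-5-methylidenehept-3-en-2-ol F3. Esterification with purchased 3,3-dimethylhex-5-enoic acid (DCC, DMAP, CH2Cl2) gives (2S,3Z)-7-(furan-3-yl)-4-methyl-5-methylidenehept-3-en-2-yl 3,3-dimethylhex-5-enoate F4. Ireland–Claisen rearrangement of F4 (LiN(i-Pr)2, THF/DMPU, Me3SiCl, −78 °C → rt, then 1 M HCl) is run through the silyl ketene acetal that has C4 cis to the silyloxy group. It then passes through a chair with the carbinol methyl equatorial; with the (S)-carbinol and the Z-olefin this should give the same C5/C10 configuration in (2S,3S,4E)-3-[4-(furan-3-yl)but-1-en-2-yl]-3-methyl-2-(2-methylpent-4-en-2-yl)hex-4-enoic acid F5. Ring-closing metathesis of the allyl and (E)-propenyl groups of F5 (second-generation Grubbs catalyst RuCl2(H2IMes)(PCy3)(=CHPh), CH2Cl2, 40 °C) closes ring A with loss of propene and gives 21.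

Step 18. The ruthenium alkylidene may fail to engage the hindered 1,1-disubstituted C9 olefin next to the quaternary C10, and the catalyst may decompose or move the methallyl double bond into conjugation before ring B closes. The fallback forms C8=C9 by carbonyl coupling; it sets out from furyl alcohol 27 and comes back at ketone 32. Silylation (t-BuMe2SiOTf, 2,6-lutidine) gives tert-butyl{[1-{(1S,2S)-2-[4-(furan-3-yl)but-1-en-2-yl]-2,6,6-trimethylcyclohexyl}-3-methylbut-3-en-1-yl]oxy}dimethylsilane F6. Cleavage of both 1,1-disubstituted olefins (OsO4 cat., NaIO4, 2,6-lutidine, dioxane/H2O) gives 4-[(tert-butyldimethylsilyl)oxy]-4-{(1S,2S)-2-[3-(furan-3-yl)propanoyl]-2,6,6-trimethylcyclohexyl}butan-2-one F7. Intramolecular McMurry coupling (TiCl3, Zn(Cu), DME, reflux, high dilution) joins C8 and C9 to give tert-butyl{[(4aS,8aS)-4-[2-(furan-3-yl)ethyl]-3,4a,8,8-tetramethyl-1,2,4a,5,6,7,8,8a-octahydronaphthalen-1-yl]oxy}dimethylsilane F8. Bu4NF gives (4aS,8aS)-4-[2-(furan-3-yl)ethyl]-3,4a,8,8-tetramethyl-1,2,4a,5,6,7,8,8a-octahydronaphthalen-1-ol F9. The furan is then oxidised under the conditions of step 16 to 4-{2-[(4aS,8aS)-4-hydroxy-2,5,5,8a-tetramethyl-3,4,4a,5,6,7,8,8a-octahydronaphthalen-1-yl]ethyl}furan-2(5H)-one F10; at −78 °C the cycloaddition to the furan is expected to outrun the ene reaction of the hindered tetrasubstituted olefin. Dess–Martin oxidation of F10 gives 32.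

Step 11. Iodonium transfer may lose chemoselectivity (attack on the furan or on the ring A olefin), or the strained trans-fused lactonisation may reverse. The fallback drops the masking and hydrogenates ring A only after ring B is closed, accepting the risk of ring-rearrangement metathesis through C1=C2; it sets out from acid 21 and comes back at ketone 32. LiAlH4 (THF, 0 °C → reflux) gives [(1S,2S)-2-[4-(furan-3-yl)but-1-en-2-yl]-2,6,6-trimethylcyclohex-3-en-1-yl]methanol F11. Dess–Martin oxidation gives (1S,2S)-2-[4-(furan-3-yl)but-1-en-2-yl]-2,6,6-trimethylcyclohex-3-ene-1-carbaldehyde F12. Addition of 26 gives 1-{(1S,2S)-2-[4-(furan-3-yl)but-1-en-2-yl]-2,6,6-trimethylcyclohex-3-en-1-yl}-3-methylbut-3-en-1-ol F13. The conditions of step 16 give 4-{3-[(1S,6S)-6-(1-hydroxy-3-methylbut-3-en-1-yl)-1,5,5-trimethylcyclohex-2-en-1-yl]but-3-en-1-yl}furan-2(5H)-one F14. Dess–Martin oxidation gives 4-{3-[(1S,6S)-1,5,5-trimethyl-6-(3-methylbut-3-enoyl)cyclohex-2-en-1-yl]but-3-en-1-yl}furan-2(5H)-one F15. Ring-closing metathesis under the conditions of step 18 gives 4-{2-[(4aS,8aS)-2,5,5,8a-tetramethyl-4-oxo-3,4,4a,5,6,8a-hexahydronaphthalen-1-yl]ethyl}furan-2(5H)-one F16. Hydrogenation with RhCl(PPh3)3/H2 then saturates only the cis-disubstituted ring A olefin of F16 and gives 32.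

Further compounds
F1 | step 10 | (2S)-pent-3-yn-2-ol | CC#C[C@H](C)O
F2 | step 10 | (2S,3Z)-4-iodopent-3-en-2-ol | C/C(I)=C/[C@H](C)O
F3 | step 10 | (2S,3Z)-7-(furan-3-yl)-4-methyl-5-methylidenehept-3-en-2-ol | C[C@H](O)/C=C(/C)\C(=C)CCc1ccoc1
F4 | step 10 | (2S,3Z)-7-(furan-3-yl)-4-methyl-5-methylidenehept-3-en-2-yl 3,3-dimethylhex-5-enoate | C=CCC(C)(C)CC(=O)O[C@@H](C)/C=C(/C)\C(=C)CCc1ccoc1
F5 | step 10 | (2S,3S,4E)-3-[4-(furan-3-yl)but-1-en-2-yl]-3-methyl-2-(2-methylpent-4-en-2-yl)hex-4-enoic acid | OC(=O)[C@@H](C(C)(C)CC=C)[C@](C)(/C=C/C)C(=C)CCc1ccoc1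
F6 | step 18 | tert-butyl{[1-{(1S,2S)-2-[4-(furan-3-yl)but-1-en-2-yl]-2,6,6-trimethylcyclohexyl}-3-methylbut-3-en-1-yl]oxy}dimethylsilane (C6 epimers) | C=C(C)CC(O[Si](C)(C)C(C)(C)C)[C@H]1C(C)(C)CCC[C@]1(C)C(=C)CCc1ccoc1
F7 | step 18 | 4-[(tert-butyldimethylsilyl)oxy]-4-{(1S,2S)-2-[3-(furan-3-yl)propanoyl]-2,6,6-trimethylcyclohexyl}butan-2-one (C6 epimers) | CC(=O)CC(O[Si](C)(C)C(C)(C)C)[C@H]1C(C)(C)CCC[C@]1(C)C(=O)CCc1ccoc1
F8 | step 18 | tert-butyl{[(4aS,8aS)-4-[2-(furan-3-yl)ethyl]-3,4a,8,8-tetramethyl-1,2,4a,5,6,7,8,8a-octahydronaphthalen-1-yl]oxy}dimethylsilane (C6 epimers) | CC(C)(C)[Si](C)(C)OC1CC(C)=C(CCc2ccoc2)[C@@]2(C)CCCC(C)(C)[C@H]12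
F9 | step 18 | (4aS,8aS)-4-[2-(furan-3-yl)ethyl]-3,4a,8,8-tetramethyl-1,2,4a,5,6,7,8,8a-octahydronaphthalen-1-ol (C6 epimers) | OC1CC(C)=C(CCc2ccoc2)[C@@]2(C)CCCC(C)(C)[C@H]12
F10 | step 18 | 4-{2-[(4aS,8aS)-4-hydroxy-2,5,5,8a-tetramethyl-3,4,4a,5,6,7,8,8a-octahydronaphthalen-1-yl]ethyl}furan-2(5H)-one (C6 epimers) | OC1CC(C)=C(CCC2=CC(=O)OC2)[C@@]2(C)CCCC(C)(C)[C@H]12
F11 | step 11 | [(1S,2S)-2-[4-(furan-3-yl)but-1-en-2-yl]-2,6,6-trimethylcyclohex-3-en-1-yl]methanol | OC[C@H]1C(C)(C)CC=C[C@]1(C)C(=C)CCc1ccoc1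
F12 | step 11 | (1S,2S)-2-[4-(furan-3-yl)but-1-en-2-yl]-2,6,6-trimethylcyclohex-3-ene-1-carbaldehyde | O=C[C@H]1C(C)(C)CC=C[C@]1(C)C(=C)CCc1ccoc1
F13 | step 11 | 1-{(1S,2S)-2-[4-(furan-3-yl)but-1-en-2-yl]-2,6,6-trimethylcyclohex-3-en-1-yl}-3-methylbut-3-en-1-ol (C6 epimers) | C=C(C)CC(O)[C@H]1C(C)(C)CC=C[C@]1(C)C(=C)CCc1ccoc1
F14 | step 11 | 4-{3-[(1S,6S)-6-(1-hydroxy-3-methylbut-3-en-1-yl)-1,5,5-trimethylcyclohex-2-en-1-yl]but-3-en-1-yl}furan-2(5H)-one (C6 epimers) | C=C(C)CC(O)[C@H]1C(C)(C)CC=C[C@]1(C)C(=C)CCC1=CC(=O)OC1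
F15 | step 11 | 4-{3-[(1S,6S)-1,5,5-trimethyl-6-(3-methylbut-3-enoyl)cyclohex-2-en-1-yl]but-3-en-1-yl}furan-2(5H)-one | C=C(C)CC(=O)[C@H]1C(C)(C)CC=C[C@]1(C)C(=C)CCC1=CC(=O)OC1
F16 | step 11 | 4-{2-[(4aS,8aS)-2,5,5,8a-tetramethyl-4-oxo-3,4,4a,5,6,8a-hexahydronaphthalen-1-yl]ethyl}furan-2(5H)-one | O=C1CC(C)=C(CCC2=CC(=O)OC2)[C@@]2(C)C=CCC(C)(C)[C@H]12
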